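The easy mistake with these runs was to take J/G as a fixed number for the chemistry: it moves with [X], and [X] moves during a run.

| setting | midnight | spring | noon | Thursday's | Monday's | Tuesday's | Saturday's |
|---|---|---|---|---|---|---|---|
| Z | 0.035 M | 0.29 M | 0.050 M | 0.025 M | 0.20 M | 0.050 M | 0.20 M |
| X | 0.065 M | 0.065 M | 0.080 M | 0.0200 M | 0.100 M | 0.0650 M | 0.250 M |
| remark | run made earlier | run made earlier | run made earlier |  |  |  |  |
| time |  |  |  | 30 min | 30 min | 30 min | 30 min |

| run | time / min | J / % | G / % |
|---|---|---|---|
| midnight | 4.00 | 12 | 29 |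
| midnight | 8.00 | 26 | 56 |
| midnight | 12.0 | 26 | 67 |
| midnight | 15.0 | 27 | 68 |
| midnight | 20.0 | 29 | 68 |
| spring | 4.00 | 8 | 30 |
| spring | 8.00 | 15 | 60 |
| spring | 12.0 | 15 | 73 |
| spring | 15.0 | 18 | 76 |
| spring | 20.0 | 18 | 77 |
| noon | 4.00 | 15 | 29 |
| noon | 8.00 | 23 | 51 |
| noon | 12.0 | 31 | 60 |
| noon | 15.0 | 32 | 64 |
| noon | 20.0 | 33 | 66 |

(standard deviation of a reading: 1.5 percentage points)

- the flasks put in order of share of J in all that became J or G or L, best first, at 30 min (Thursday's / Monday's / Tuesday's / Saturday's)
- the share of J in all that became J or G or L of the flask you put first, at 30 min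
- the share of J in all that became J or G or L of the flask you put last, at 30 min

- what was read earlier has a scatter of 1.5 percentage points, one standard deviation
- a reading or a percentage of J counts all its forms, free or not

I set my scale at the symmetric case. From the last readings of the midnight and noon runs, averaged, [X]·G/J came to 0.156 M: the even-split concentration, the [X] at which J and G form equally, the inverse of a selectivity factor. So I wrote

share of J = mean [X] / (mean [X] + 0.156 M)

I counted J and G only, as the noon run's last readings already sum to 99.0%. At its charged [X] the spring run should have given 29.4%, but J read 18%, so I assumed one X spent per J and all Z reacted. Each estimate then fed the next: share, J formed, mean of charged and final [X], new share. The third figure on each line reforges the weak link, that plain mean. With one X per J, [X] decays exponentially in G, so I replaced it by the logarithmic mean.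

Saturday's: 54.7%, 55.6%, 54.8%

Monday's: 28.1%, 31.5%, 28.8%

Tuesday's: 27.0%, 27.2%, 27.1%

Thursday's: 10.6%, 10.7%, 10.7%

I committed to the third figures.

The forecast said Saturday's > Monday's > Tuesday's > Thursday's, with 54% and 10.5%, slightly below mine, and warned that “Saturday's is a long extrapolation in X”.

The flask gave Saturday's > Monday's > Tuesday's > Thursday's, with 55.6% and 11.3%.

    E → G (k = 0.00393 s⁻¹)
    Z → E (k = 0.00669 s⁻¹)
    Q ⇌ J, rate k3*(cs3 - [J]) while solid is left; crystals form when [J] > cs3 (solubility = 0.920 mM, k = 0.0237 s⁻¹)
    X + E → J (k = 0.0276 L mol⁻¹ s⁻¹)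
    X + J → L (k = 0.00195 L mol⁻¹ s⁻¹)

Through 0.156 M, Saturday's 55.6% stands for a mean [X] of 0.195 M, between the charged 0.250 M and the 0.134 M left at 30.0 min. The neighbouring flask was Saturday's with X lowered to 0.15 M. The same chain gave 39.3%, then 41.5% by the plain mean, and 39.7% by the logarithmic mean. That flask gave a share of 41.3%, with G at 58.2% and X left at 44% of its charge.

(The data stem from a simulated flask with made-up constants; scatter was added.)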